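The carbocycle is traced back to D-glucose: ring atoms C1 (ketone), C4 (tertiary carbinol), C5 and C6 (oxirane) are hexose C5, C2, C3 and C4, and the enone bond C2–C3 is the hexose C6–C1 bond. One operation, the mercury-catalysed Ferrier carbocyclisation of hex-5-enopyranoside 11, opens the pyranose and closes the cyclohexanone ring with all three oxygenated stereocentres already in place. Precursor 11 is a methyl β-D-lyxo-hex-5-enopyranoside carrying the C2 vinyl and hydroxyl groups, a 3-O-PMB ether and a 4-O-mesylate, so the leaving group for the later oxirane closure is set before the ring forms. Copper amidation and a Heck coupling then attach the two polyene amide chains.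

Key step: step 9

Remark: the carbocycle is numbered as in the target throughout (C1 ketone, C2 nitrogen-bearing carbon, C4 carbinol, C5/C6 oxirane), the target being the (4R,5S,6R) isomer; 13 is drawn as its expected major C3 epimer and either epimer converges in step 10.

Step 1
Reactants: 1 methyl β-D-glucopyranoside
Product: 2 methyl 4,6-O-[(R)-benzylidene]-β-D-glucopyranoside
Conditions: PhCH(OMe)2, CSA (cat.), MeCN, 50 °C
Reagents that add atoms: benzaldehyde dimethyl acetal, COC(OC)c1ccccc1
Why: Acid-catalysed transacetalisation gives the thermodynamically preferred six-membered 4,6-acetal with equatorial phenyl (R at the acetal carbon), leaving only O2–H and O3–H free.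

Step 2
Reactants: 2 methyl 4,6-O-[(R)-benzylidene]-β-D-glucopyranoside
Product: 4 methyl 4,6-O-[(R)-benzylidene]-3-O-(4-methoxybenzyl)-β-D-glucopyranoside, via 2,3-O-dibutylstannylene acetal 3 (not isolated)
Conditions: Bu2SnO, toluene, reflux (Dean–Stark); then PMBCl, Bu4NI (cat.), 80 °C
Reagents that add atoms: 4-methoxybenzyl chloride, COc1ccc(CCl)cc1
Why: Stannylene-acetal-mediated monoalkylation of the trans-diequatorial 2,3-diol is expected to favour O3, the oxygen remote from the electron-withdrawing anomeric centre in 4,6-O-benzylidene β-glucosides, and any 2-O-ether is removed by chromatography.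

Step 3
Reactants: 4 methyl 4,6-O-[(R)-benzylidene]-3-O-(4-methoxybenzyl)-β-D-glucopyranoside
Product: 5 methyl 4,6-O-[(R)-benzylidene]-3-O-(4-methoxybenzyl)-β-D-arabino-hexopyranosid-2-ulose
Conditions: Dess–Martin periodinane, CH2Cl2, rt
Reagents that add atoms: none
Why: Dess–Martin oxidation converts the only free (secondary) hydroxyl into the 2-ulose under near-neutral conditions that spare the acetal and the PMB ether and avoid β-elimination across C3–C4.

Step 4
Reactants: 5 methyl 4,6-O-[(R)-benzylidene]-3-O-(4-methoxybenzyl)-β-D-arabino-hexopyranosid-2-ulose; 6 vinylmagnesium bromide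
Product: 7 methyl 4,6-O-[(R)-benzylidene]-3-O-(4-methoxybenzyl)-2-C-vinyl-β-D-mannopyranoside
Conditions: THF, −78 → −40 °C; then aq. NH4Cl
Reagents that add atoms: none
Why: Grignard 1,2-addition to the conformationally locked 2-ulose should occur along the equatorial trajectory from the α face, anti to the β-methoxy group, which sets C2 with axial hydroxyl and equatorial vinyl (manno configuration), the sense known for hydride and organometallic additions to β-glycosid-2-uloses.

Step 5
Reactants: 7 methyl 4,6-O-[(R)-benzylidene]-3-O-(4-methoxybenzyl)-2-C-vinyl-β-D-mannopyranoside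
Product: 8 methyl 3-O-(4-methoxybenzyl)-2-C-vinyl-β-D-mannopyranoside
Conditions: TsOH·H2O (cat.), MeOH, rt
Reagents that add atoms: none
Why: Acid-catalysed transacetalisation to methanol removes the benzylidene group at room temperature, conditions under which the PMB ether, the methyl glycoside and the tertiary allylic alcohol (whose ionisation is disfavoured next to the anomeric carbon) should persist.

Step 6
Reactants: 8 methyl 3-O-(4-methoxybenzyl)-2-C-vinyl-β-D-mannopyranoside
Product: 9 methyl 6-deoxy-6-iodo-3-O-(4-methoxybenzyl)-2-C-vinyl-β-D-mannopyranoside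
Conditions: PPh3, I2, imidazole, THF, 0 °C → rt
Reagents that add atoms: iodine, II
Why: Garegg–Samuelsson (Appel-type) iodination is selective for the primary hydroxyl over the secondary O4–H and the tertiary O2–H.

Step 7
Reactants: 9 methyl 6-deoxy-6-iodo-3-O-(4-methoxybenzyl)-2-C-vinyl-β-D-mannopyranoside
Product: 10 methyl 6-deoxy-6-iodo-4-O-methanesulfonyl-3-O-(4-methoxybenzyl)-2-C-vinyl-β-D-mannopyranoside
Conditions: MsCl, pyridine, 0 °C → rt
Reagents that add atoms: methanesulfonyl chloride, CS(=O)(=O)Cl
Why: Sulfonylation of the only secondary alcohol (the tertiary one is inert) places at sugar C4 the equatorial leaving group, trans to O3, that the oxirane closure will displace, so that no α-hydroxy ketone has to be handled after the ring is built.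

Step 8
Reactants: 10 methyl 6-deoxy-6-iodo-4-O-methanesulfonyl-3-O-(4-methoxybenzyl)-2-C-vinyl-β-D-mannopyranoside
Product: 11 methyl 6-deoxy-4-O-methanesulfonyl-3-O-(4-methoxybenzyl)-2-C-vinyl-β-D-lyxo-hex-5-enopyranoside
Conditions: AgF, pyridine, rt, dark
Reagents that add atoms: none
Why: Silver-assisted E2 dehydroiodination of a 6-deoxy-6-iodopyranoside is the classical entry to hex-5-enopyranosides and is compatible with the neighbouring equatorial sulfonate, which has no anti-periplanar ring hydrogen for a competing elimination in the chair.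

Step 9
Reactants: 11 methyl 6-deoxy-4-O-methanesulfonyl-3-O-(4-methoxybenzyl)-2-C-vinyl-β-D-lyxo-hex-5-enopyranoside
Product: 13 (3S,4R,5S,6S)-3,4-dihydroxy-6-(methanesulfonyloxy)-5-[(4-methoxybenzyl)oxy]-4-vinylcyclohexan-1-one, via α-mercurio ketoaldehyde 12 (not isolated)
Conditions: Hg(OCOCF3)2 (10 mol %), acetone/H2O (2:1), 0 °C → rt
Reagents that add atoms: water, O
Why: Divalent mercury adds to the electron-rich exocyclic enol ether and water is delivered to sugar C5, the hemiketal collapses with loss of methanol to the open 1,5-ketoaldehyde 12 carrying mercury on the former C6, and this α-mercurio ketone (a mercury enolate equivalent) attacks the aldehyde to forge the bond that becomes C2–C3 of the carbocycle, after which protonolysis returns the mercury salt. This is the Ferrier carbocyclisation of 6-deoxyhex-5-enopyranosides in its catalytic form, which tolerates sulfonates, benzyl-type ethers and free hydroxyl groups. The single ring closes in a 6-(enolendo)-exo-trig aldol. The only new stereocentre, the C3 carbinol, is expected to form mainly trans to the C5 ether through a chair-like transition state, and since step 10 removes it either epimer serves. The selectivity the step needs is chemoselectivity for the enol ether over the vinyl group, which should be secured because the vinyl group is an unactivated alkene on a quaternary carbon flanked by electron-withdrawing oxygens, while the site of C–C bond formation is fixed by the position of mercury and the three glucose-derived centres are not enolised under these nearly neutral conditions.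

Step 10
Reactants: 13 (3S,4R,5S,6S)-3,4-dihydroxy-6-(methanesulfonyloxy)-5-[(4-methoxybenzyl)oxy]-4-vinylcyclohexan-1-one
Product: 15 (4R,5S,6S)-4-hydroxy-6-(methanesulfonyloxy)-5-[(4-methoxybenzyl)oxy]-4-vinylcyclohex-2-en-1-one, via 3-O-mesylate 14 (not isolated)
Conditions: MsCl, Et3N, CH2Cl2, 0 °C
Reagents that add atoms: none
Why: Sulfonylation of the secondary β-hydroxyl (the tertiary one is inert) followed by E1cB loss of mesylate through the C2 enolate is the standard dehydration of Ferrier products, it removes the undefined carbinol centre, and a short reaction time at 0 °C limits competing loss of the C5 ether through the C6 enolate.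

Step 11
Reactants: 15 (4R,5S,6S)-4-hydroxy-6-(methanesulfonyloxy)-5-[(4-methoxybenzyl)oxy]-4-vinylcyclohex-2-en-1-one
Product: 16 (4R,5S,6S)-4,5-dihydroxy-6-(methanesulfonyloxy)-4-vinylcyclohex-2-en-1-one
Conditions: DDQ, CH2Cl2/pH 7 buffer, 0 °C → rt
Reagents that add atoms: none
Why: DDQ oxidises the electron-rich PMB ether by hydride abstraction and the oxocarbenium ion is hydrolysed, which frees O5–H under neutral conditions that do not disturb the α-mesyloxy enone, the vinyl group or the tertiary alcohol.

Step 12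
Reactants: 16 (4R,5S,6S)-4,5-dihydroxy-6-(methanesulfonyloxy)-4-vinylcyclohex-2-en-1-one
Product: 17 (4R,5S,6R)-5,6-epoxy-4-hydroxy-4-vinylcyclohex-2-en-1-one
Conditions: K2CO3, MeOH, 0 °C
Reagents that add atoms: none
Why: In this intramolecular Williamson etherification (3-exo-tet SN2) the C5 alkoxide displaces the trans, α-keto-activated C6 mesylate with inversion, so the oxirane forms on the face of the C4 hydroxyl and C6 becomes R.

Step 13
Reactants: 17 (4R,5S,6R)-5,6-epoxy-4-hydroxy-4-vinylcyclohex-2-en-1-one
Product: 18 (4R,5S,6R)-5,6-epoxy-4-hydroxy-2-iodo-4-vinylcyclohex-2-en-1-one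
Conditions: I2, pyridine/CH2Cl2, 0 °C → rt
Reagents that add atoms: iodine, II
Why: Johnson α-iodination (reversible conjugate addition of pyridine, iodination of the resulting enolate, elimination) installs iodine at C2 of the enone, a method established on oxygenated 5,6-epoxycyclohex-2-enones, while the isolated vinyl group adds iodine only reversibly.

Step 14
Reactants: 19 cyclohexanecarboxaldehyde; 20 triethyl (E)-4-phosphonocrotonate
Product: 22 (2E,4E)-5-cyclohexylpenta-2,4-dienoic acid, via ethyl dienoate 21 (not isolated)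
Conditions: LiOH·H2O, 4 Å MS, THF, reflux; then H2O, 50 °C; then 1 M HCl
Reagents that add atoms: lithium hydroxide, [Li+].[OH-]
Why: The vinylogous Horner–Wadsworth–Emmons olefination of the stabilised phosphonate should give mainly the (2E,4E)-dienoate, and the same hydroxide then saponifies the ester in the pot, the acid being purified by crystallisation.

Step 15
Reactants: 22 (2E,4E)-5-cyclohexylpenta-2,4-dienoic acid
Product: 24 (2E,4E)-5-cyclohexylpenta-2,4-dienamide, via dienoyl chloride 23 (not isolated)
Conditions: (COCl)2, DMF (cat.), CH2Cl2, 0 °C → rt; then conc. aq. NH3, 0 °C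
Reagents that add atoms: ammonia, N
Why: Acyl chloride formation and ammonolysis convert the acid into the primary amide without affecting the diene geometry.

Step 16
Reactants: 18 (4R,5S,6R)-5,6-epoxy-4-hydroxy-2-iodo-4-vinylcyclohex-2-en-1-one; 24 (2E,4E)-5-cyclohexylpenta-2,4-dienamide
Product: 25 (4R,5S,6R)-2-[(2E,4E)-5-cyclohexylpenta-2,4-dienamido]-5,6-epoxy-4-hydroxy-4-vinylcyclohex-2-en-1-one
Conditions: CuI (10 mol %), N,N'-dimethylethylenediamine (20 mol %), Cs2CO3, THF, 50 °C
Reagents that add atoms: none
Why: Goldberg–Buchwald copper-catalysed amidation of a vinyl iodide, here an activated α-iodoenone, forms the C2–N bond at the position of the halogen under aprotic carbonate conditions that the oxirane should tolerate, and the tertiary alcohol cannot undergo Payne migration because it is cis to the oxirane.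

Step 17
Reactants: 26 cyclopentane-1,3-dione
Product: 27 2-nitrocyclopentane-1,3-dione
Conditions: fuming HNO3, Et2O, 0 °C
Reagents that add atoms: nitric acid, O[N+](=O)[O-]
Why: Electrophilic nitration at C2 of the enolised 1,3-dione is the standard behaviour of cyclic β-diketones.

Step 18
Reactants: 27 2-nitrocyclopentane-1,3-dione
Product: 28 2-amino-3-hydroxycyclopent-2-en-1-one hydrochloride
Conditions: H2 (1 atm), 10% Pd/C, MeOH, HCl
Reagents that add atoms: hydrogen chloride, Cl
Why: Catalytic hydrogenation reduces the nitro group to the amine, which is held as the hydrochloride so that the electron-rich aminodione neither oxidises nor self-condenses.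

Step 19
Reactants: 29 ethyl (E)-4-oxobut-2-enoate
Product: 30 ethyl (2E,4E)-5-iodopenta-2,4-dienoate
Conditions: CrCl2, CHI3, THF, 0 °C
Reagents that add atoms: iodoform, IC(I)I
Why: In the Takai olefination the geminal dichromium species formed from CHI3 and CrCl2 adds to the aldehyde and eliminates to the (E)-vinyl iodide, chemoselectively in the presence of the conjugated ester.

Step 20
Reactants: 30 ethyl (2E,4E)-5-iodopenta-2,4-dienoate
Product: 31 (2E,4E)-5-iodopenta-2,4-dienoic acid
Conditions: LiOH, THF/H2O, 0 °C → rt; then 1 M HCl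
Reagents that add atoms: lithium hydroxide, [Li+].[OH-]
Why: Saponification of the ethyl ester at or below room temperature leaves the vinyl iodide and the diene geometry unchanged.

Step 21
Reactants: 31 (2E,4E)-5-iodopenta-2,4-dienoic acid; 28 2-amino-3-hydroxycyclopent-2-en-1-one hydrochloride
Product: 33 (2E,4E)-N-(2-hydroxy-5-oxocyclopent-1-en-1-yl)-5-iodopenta-2,4-dienamide, via iododienoyl chloride 32 (not isolated)
Conditions: (COCl)2, DMF (cat.), CH2Cl2, 0 °C; then 28, Et3N, CH2Cl2/DMF, 0 °C → rt
Reagents that add atoms: none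
Why: N-Acylation of the amine salt by the acid chloride in the presence of base gives the amide, the thermodynamically preferred acylation site, any O-acylated enol being cleaved on aqueous work-up.

Step 22
Reactants: 25 (4R,5S,6R)-2-[(2E,4E)-5-cyclohexylpenta-2,4-dienamido]-5,6-epoxy-4-hydroxy-4-vinylcyclohex-2-en-1-one; 33 (2E,4E)-N-(2-hydroxy-5-oxocyclopent-1-en-1-yl)-5-iodopenta-2,4-dienamide
Product: 34 (4R,5S,6R)-2-[(2E,4E)-5-cyclohexylpenta-2,4-dienamido]-5,6-epoxy-4-hydroxy-4-{(1E,3E,5E)-7-[(2-hydroxy-5-oxocyclopent-1-en-1-yl)amino]-7-oxohepta-1,3,5-trien-1-yl}cyclohex-2-en-1-one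
Conditions: Pd(OAc)2 (10 mol %), Bu4NCl, NaHCO3, DMF, rt → 40 °C, dark; then aq. NaH2PO4
Reagents that add atoms: none
Why: In this Heck coupling under Jeffery conditions zerovalent palladium inserts into the dienyl C–I bond, the dienylpalladium adds across the monosubstituted vinyl group with carbon at the terminus, and because the adjacent C4 is quaternary the only syn β-hydrogen lies on the former terminal carbon, so elimination gives the (E)-alkene and completes the all-E triene with the iodide geometry retained.

Compound list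
1 | methyl β-D-glucopyranoside | OC[C@H]1O[C@@H](OC)[C@H](O)[C@@H](O)[C@@H]1O | starting material
2 | methyl 4,6-O-[(R)-benzylidene]-β-D-glucopyranoside | c1ccccc1[C@@H]2OC[C@H]3O[C@@H](OC)[C@H](O)[C@@H](O)[C@@H]3O2 | intermediate
3 | methyl 4,6-O-[(R)-benzylidene]-2,3-O-(dibutylstannylene)-β-D-glucopyranoside | c1ccccc1[C@@H]2OC[C@H]3O[C@@H](OC)[C@H](O[Sn]4(CCCC)CCCC)[C@@H](O4)[C@@H]3O2 | intermediate
4 | methyl 4,6-O-[(R)-benzylidene]-3-O-(4-methoxybenzyl)-β-D-glucopyranoside | c1ccccc1[C@@H]2OC[C@H]3O[C@@H](OC)[C@H](O)[C@@H](OCc4ccc(OC)cc4)[C@@H]3O2 | intermediate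
5 | methyl 4,6-O-[(R)-benzylidene]-3-O-(4-methoxybenzyl)-β-D-arabino-hexopyranosid-2-ulose | c1ccccc1[C@@H]2OC[C@H]3O[C@@H](OC)C(=O)[C@@H](OCc4ccc(OC)cc4)[C@@H]3O2 | intermediate
6 | vinylmagnesium bromide | C=C[Mg]Br | starting material
7 | methyl 4,6-O-[(R)-benzylidene]-3-O-(4-methoxybenzyl)-2-C-vinyl-β-D-mannopyranoside (axial 2-hydroxyl, equatorial vinyl) | c1ccccc1[C@@H]2OC[C@H]3O[C@@H](OC)[C@@](C=C)(O)[C@@H](OCc4ccc(OC)cc4)[C@@H]3O2 | intermediate
8 | methyl 3-O-(4-methoxybenzyl)-2-C-vinyl-β-D-mannopyranoside | OC[C@H]1O[C@@H](OC)[C@@](C=C)(O)[C@@H](OCc2ccc(OC)cc2)[C@@H]1O | intermediate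
9 | methyl 6-deoxy-6-iodo-3-O-(4-methoxybenzyl)-2-C-vinyl-β-D-mannopyranoside | IC[C@H]1O[C@@H](OC)[C@@](C=C)(O)[C@@H](OCc2ccc(OC)cc2)[C@@H]1O | intermediate
10 | methyl 6-deoxy-6-iodo-4-O-methanesulfonyl-3-O-(4-methoxybenzyl)-2-C-vinyl-β-D-mannopyranoside | IC[C@H]1O[C@@H](OC)[C@@](C=C)(O)[C@@H](OCc2ccc(OC)cc2)[C@@H]1OS(C)(=O)=O | intermediate
11 | methyl 6-deoxy-4-O-methanesulfonyl-3-O-(4-methoxybenzyl)-2-C-vinyl-β-D-lyxo-hex-5-enopyranoside | C=C1O[C@@H](OC)[C@@](C=C)(O)[C@@H](OCc2ccc(OC)cc2)[C@@H]1OS(C)(=O)=O | intermediate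
12 | 6-deoxy-4-O-methanesulfonyl-3-O-(4-methoxybenzyl)-6-[(trifluoroacetoxy)mercurio]-2-C-vinyl-D-lyxo-hexos-5-ulose (open-chain α-mercurio ketoaldehyde) | O=C[C@](O)(C=C)[C@@H](OCc1ccc(OC)cc1)[C@H](OS(C)(=O)=O)C(=O)C[Hg]OC(=O)C(F)(F)F | intermediate
13 | (3S,4R,5S,6S)-3,4-dihydroxy-6-(methanesulfonyloxy)-5-[(4-methoxybenzyl)oxy]-4-vinylcyclohexan-1-one | C1[C@H](O)[C@](O)(C=C)[C@@H](OCc2ccc(OC)cc2)[C@H](OS(C)(=O)=O)C1=O | intermediate
14 | 3-O-methanesulfonate of 13 (4-hydroxy-3,6-bis(methanesulfonyloxy)-5-[(4-methoxybenzyl)oxy]-4-vinylcyclohexan-1-one, configuration as in 13) | C1[C@H](OS(C)(=O)=O)[C@](O)(C=C)[C@@H](OCc2ccc(OC)cc2)[C@H](OS(C)(=O)=O)C1=O | intermediate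
15 | (4R,5S,6S)-4-hydroxy-6-(methanesulfonyloxy)-5-[(4-methoxybenzyl)oxy]-4-vinylcyclohex-2-en-1-one | C1=C[C@](O)(C=C)[C@@H](OCc2ccc(OC)cc2)[C@H](OS(C)(=O)=O)C1=O | intermediate
16 | (4R,5S,6S)-4,5-dihydroxy-6-(methanesulfonyloxy)-4-vinylcyclohex-2-en-1-one | C1=C[C@](O)(C=C)[C@@H](O)[C@H](OS(C)(=O)=O)C1=O | intermediate
17 | (4R,5S,6R)-5,6-epoxy-4-hydroxy-4-vinylcyclohex-2-en-1-one (oxirane cis to the hydroxyl) | C1=C[C@](O)(C=C)[C@H]2O[C@H]2C1=O | intermediate
18 | (4R,5S,6R)-5,6-epoxy-4-hydroxy-2-iodo-4-vinylcyclohex-2-en-1-one | IC1=C[C@](O)(C=C)[C@H]2O[C@H]2C1=O | intermediate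
19 | cyclohexanecarboxaldehyde | O=CC1CCCCC1 | starting material
20 | triethyl (E)-4-phosphonocrotonate | CCOC(=O)/C=C/CP(=O)(OCC)OCC | starting material
21 | ethyl (2E,4E)-5-cyclohexylpenta-2,4-dienoate | CCOC(=O)/C=C/C=C/C1CCCCC1 | intermediate
22 | (2E,4E)-5-cyclohexylpenta-2,4-dienoic acid | OC(=O)/C=C/C=C/C1CCCCC1 | intermediate
23 | (2E,4E)-5-cyclohexylpenta-2,4-dienoyl chloride | ClC(=O)/C=C/C=C/C1CCCCC1 | intermediate
24 | (2E,4E)-5-cyclohexylpenta-2,4-dienamide | NC(=O)/C=C/C=C/C1CCCCC1 | intermediate
25 | (4R,5S,6R)-2-[(2E,4E)-5-cyclohexylpenta-2,4-dienamido]-5,6-epoxy-4-hydroxy-4-vinylcyclohex-2-en-1-one | O=C(/C=C/C=C/C1CCCCC1)NC1=C[C@](O)(C=C)[C@H]2O[C@H]2C1=O | intermediate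
26 | cyclopentane-1,3-dione | O=C1CCC(=O)C1 | starting material
27 | 2-nitrocyclopentane-1,3-dione (drawn as its enol) | O=C1CCC(O)=C1[N+](=O)[O-] | intermediate
28 | 2-amino-3-hydroxycyclopent-2-en-1-one hydrochloride | Cl.NC1=C(O)CCC1=O | intermediate
29 | ethyl (E)-4-oxobut-2-enoate | CCOC(=O)/C=C/C=O | starting material
30 | ethyl (2E,4E)-5-iodopenta-2,4-dienoate | CCOC(=O)/C=C/C=C/I | intermediate
31 | (2E,4E)-5-iodopenta-2,4-dienoic acid | OC(=O)/C=C/C=C/I | intermediate
32 | (2E,4E)-5-iodopenta-2,4-dienoyl chloride | ClC(=O)/C=C/C=C/I | intermediate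
33 | (2E,4E)-N-(2-hydroxy-5-oxocyclopent-1-en-1-yl)-5-iodopenta-2,4-dienamide | O=C(/C=C/C=C/I)NC1=C(O)CCC1=O | intermediate
34 | (4R,5S,6R)-2-[(2E,4E)-5-cyclohexylpenta-2,4-dienamido]-5,6-epoxy-4-hydroxy-4-{(1E,3E,5E)-7-[(2-hydroxy-5-oxocyclopent-1-en-1-yl)amino]-7-oxohepta-1,3,5-trien-1-yl}cyclohex-2-en-1-one | O=C(/C=C/C=C/C1CCCCC1)NC1=C[C@](O)(/C=C/C=C/C=C/C(=O)NC2=C(O)CCC2=O)[C@H]2O[C@H]2C1=O | target

Total step count: 22.
Longest linear sequence: 15 steps (steps 1–13, then 16 and 22).

Steps most likely to fail

Step 9. The mercury salt may add to the vinyl group and be held there as an alkylmercury species, so that catalytic turnover stops, or the allylic mesylate may ionise before the enol ether is hydrated. The fallback avoids mercury and sets out from 11. Hydration of the enol ether with dilute aqueous H2SO4 in dioxane at room temperature, followed by spontaneous loss of methanol from the hemiacetal, should give the open-chain 6-deoxy-4-O-methanesulfonyl-3-O-(4-methoxybenzyl)-2-C-vinyl-D-lyxo-hexos-5-ulose F1. This methyl ketone–aldehyde is then closed by an amine-catalysed intramolecular aldol reaction (L-proline, DMSO, room temperature; 6-(enolendo)-exo-trig through the methyl-side enamine), which comes back to the route at 13.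

Step 16. The weakly nucleophilic dienamide may couple slowly, and during the heating with carbonate and copper iodide the epoxy enone may degrade through oxirane opening by iodide or base-induced fragmentation. The fallback sets out from 18 and brings in the nitrogen first and the acyl group last. Copper-catalysed azidation at room temperature (NaN3, CuI, sodium ascorbate NaC6H7O6, N,N'-dimethylethylenediamine, EtOH/H2O) should give (4R,5S,6R)-2-azido-5,6-epoxy-4-hydroxy-4-vinylcyclohex-2-en-1-one F2. Staudinger reduction (PPh3, THF/H2O) converts it into (4R,5S,6R)-2-amino-5,6-epoxy-4-hydroxy-4-vinylcyclohex-2-en-1-one F3. N-Acylation of this aminoenone with dienoyl chloride 23 (made from 22 with oxalyl chloride as in step 15) and pyridine in CH2Cl2 at 0 °C comes back to the route at 25.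

Step 22. Insertion into the hindered vinyl group may be slow, so that homocoupling or geometrical isomerisation of the dienyl iodide and base-induced decay of the polyene product take over. The fallback sets out from 25 and splits the bond formation into two milder events. Cross-metathesis with vinylboronic acid pinacol ester (second-generation Hoveyda–Grubbs catalyst, CH2Cl2, 40 °C; the terminal alkene reacts, the conjugated amide alkenes should not) gives (4R,5S,6R)-2-[(2E,4E)-5-cyclohexylpenta-2,4-dienamido]-5,6-epoxy-4-hydroxy-4-[(E)-2-(4,4,5,5-tetramethyl-1,3,2-dioxaborolan-2-yl)ethenyl]cyclohex-2-en-1-one F4. Suzuki–Miyaura coupling of this boronate with iodide 33 (Pd(PPh3)4, K3PO4, THF/H2O, room temperature) then comes back to the route at 34.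

Further compounds
F1 | step 9 | 6-deoxy-4-O-methanesulfonyl-3-O-(4-methoxybenzyl)-2-C-vinyl-D-lyxo-hexos-5-ulose | O=C[C@](O)(C=C)[C@@H](OCc1ccc(OC)cc1)[C@H](OS(C)(=O)=O)C(C)=O
F2 | step 16 | (4R,5S,6R)-2-azido-5,6-epoxy-4-hydroxy-4-vinylcyclohex-2-en-1-one | [N-]=[N+]=NC1=C[C@](O)(C=C)[C@H]2O[C@H]2C1=O
F3 | step 16 | (4R,5S,6R)-2-amino-5,6-epoxy-4-hydroxy-4-vinylcyclohex-2-en-1-one | NC1=C[C@](O)(C=C)[C@H]2O[C@H]2C1=O
F4 | step 22 | (4R,5S,6R)-2-[(2E,4E)-5-cyclohexylpenta-2,4-dienamido]-5,6-epoxy-4-hydroxy-4-[(E)-2-(4,4,5,5-tetramethyl-1,3,2-dioxaborolan-2-yl)ethenyl]cyclohex-2-en-1-one | O=C(/C=C/C=C/C1CCCCC1)NC1=C[C@](O)(/C=C/B2OC(C)(C)C(C)(C)O2)[C@H]2O[C@H]2C1=O
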